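**Plan**

- Retrosynthesis: the C5 styryl C=C is cut by phosphonate olefination; ring A is then cut at C3a–C4 and C7a–C7 into a lactone-derived cyclic silyl ketene acetal and a 3-methoxy-2-pyrone-5-carboxylate (CO2 and silanol are lost in the forward sense); the lactone is cut at C2–C3 by a syn-aldol.
- Enabling feature: O1–C2–C3–C3a–C7a is a trans-5-aryl-4-(hydroxymethyl)butyrolactone (lactone O = O1, C5 = C2, C4 = C3, α-carbon = C3a, carbonyl carbon = C7a). Ring A carries OMe on C7 next to O1 and a carbon substituent on C5 para to O1, which is the benzoate pattern a 3-methoxy-2-pyrone-5-carboxylate delivers.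
- Forward order: aldol, then the lactone (the future dihydrofuran ring), then ring A by (4+2) benzannulation, then ester to aldehyde, stilbene, and global desilylation.
- Stereochemistry: C2 (R) and C3 (S) both come from one Evans syn-aldol with (R)-4-benzyloxazolidin-2-one. The syn adduct maps onto the trans lactone and neither centre is enolisable afterwards. The E alkene comes from the Horner–Wadsworth–Emmons step.

Key step: step 12

Remark: the target is read as the (2R,3S)-trans isomer; the double-bond geometry of the acyclic pyrone precursors 20 and 21 is left open because it equilibrates before lactonisation.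

**Route**

Step 1
Reactants: 1 vanillin (4-hydroxy-3-methoxybenzaldehyde)
Product: 2 3-methoxy-4-(triisopropylsilyloxy)benzaldehyde
Conditions: TIPSCl, imidazole, DMF, rt
Reagents that add atoms: triisopropylsilyl chloride CC(C)[Si](Cl)(C(C)C)C(C)C
Why: Imidazole-promoted silylation of the phenol (silyl ether formation) gives a base-stable, fluoride-labile TIPS ether.

Step 2
Reactants: 3 (R)-4-benzyloxazolidin-2-one; 4 pent-4-enoyl chloride
Product: 5 (R)-4-benzyl-3-(pent-4-enoyl)oxazolidin-2-one
Conditions: Et3N, DMAP (cat.), CH2Cl2, 0 °C to rt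
Reagents that add atoms: none
Why: N-acylation of the oxazolidinone by the acid chloride (nucleophilic acyl substitution with DMAP catalysis) gives the imide needed for auxiliary-controlled enolisation.

Step 3
Reactants: 5 (R)-4-benzyl-3-(pent-4-enoyl)oxazolidin-2-one; 2 3-methoxy-4-(triisopropylsilyloxy)benzaldehyde
Product: 8 (R)-4-benzyl-3-{(2R)-2-[(R)-hydroxy(3-methoxy-4-(triisopropylsilyloxy)phenyl)methyl]pent-4-enoyl}oxazolidin-2-one, via boron enolate 6 (not isolated), via boron aldolate 7 (not isolated)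
Conditions: Bu2BOTf, iPr2NEt, CH2Cl2, −78 to 0 °C; then 2, −78 to 0 °C; then pH 7 buffer, MeOH, 30% H2O2, 0 °C
Reagents that add atoms: none
Why: Evans syn-aldol reaction, in which the (Z)-boron enolate adds to the aldehyde through a chair Zimmerman–Traxler transition state on the face away from the benzyl group of the auxiliary, so that the α-centre (2R) and the carbinol centre (R) are set together.

Step 4
Reactants: 8 the syn-aldol imide
Product: 9 (1R,2S)-1-[3-methoxy-4-(triisopropylsilyloxy)phenyl]-2-(prop-2-en-1-yl)propane-1,3-diol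
Conditions: LiBH4, MeOH (1 equiv), THF, 0 °C
Reagents that add atoms: none
Why: Reductive cleavage of the imide by LiBH4 should release the 1,3-diol and the auxiliary without touching the aryl silyl ether or the alkene and without epimerisation.

Step 5
Reactants: 9 the 1,3-diol
Product: 10 (1R,2S)-2-[(tert-butyldimethylsilyloxy)methyl]-1-[3-methoxy-4-(triisopropylsilyloxy)phenyl]pent-4-en-1-ol
Conditions: TBSCl (1.05 equiv), imidazole, CH2Cl2, 0 °C
Reagents that add atoms: tert-butyldimethylsilyl chloride CC(C)(C)[Si](C)(C)Cl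
Why: Sterically controlled silylation should protect the primary hydroxyl and leave the hindered benzylic hydroxyl free for ring closure.

Step 6
Reactants: 10 the homoallylic benzylic alcohol
Product: 13 (4S,5R)-4-[(tert-butyldimethylsilyloxy)methyl]-5-[3-methoxy-4-(triisopropylsilyloxy)phenyl]oxolan-2-ol (anomer mixture), via triol 11 (not isolated), via hydroxy aldehyde 12 (not isolated)
Conditions: OsO4 (cat.), NaIO4, 2,6-lutidine, dioxane–H2O, rt
Reagents that add atoms: osmium tetroxide O=[Os](=O)(=O)=O; sodium periodate [Na+].[O-]I(=O)(=O)=O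
Why: Lemieux–Johnson cleavage (dihydroxylation, then glycol fission) spares the electron-rich arene, and the aldehyde should be trapped at once by the benzylic hydroxyl as the five-membered lactol.

Step 7
Reactants: 13 the lactol
Product: 14 (4S,5R)-4-[(tert-butyldimethylsilyloxy)methyl]-5-[3-methoxy-4-(triisopropylsilyloxy)phenyl]oxolan-2-one
Conditions: (n-Pr4N)RuO4 (cat.), NMO, 4 Å MS, CH2Cl2, rt
Reagents that add atoms: none
Why: Ley–Griffith oxidation converts the lactol into the γ-lactone under neutral conditions that leave the silyl ethers and the benzylic C–O bond intact.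

Step 8
Reactants: 14 the trans lactone
Product: 16 (2R,3S)-5-(tert-butyldimethylsilyloxy)-3-[(tert-butyldimethylsilyloxy)methyl]-2-[3-methoxy-4-(triisopropylsilyloxy)phenyl]-2,3-dihydrofuran, via lithium enolate 15 (not isolated)
Conditions: LiN(iPr)2, THF, −78 °C; then TBSCl, DMPU, −78 to 0 °C; pentane, filtration, used crude
Reagents that add atoms: tert-butyldimethylsilyl chloride CC(C)(C)[Si](C)(C)Cl
Why: Kinetic deprotonation at the only enolisable carbon of the lactone and O-silylation in the presence of DMPU (silyl ketene acetal formation) should give the cyclic ketene acetal, the two stereocentres not being acidic.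

Step 9
Reactants: 17 dimethyl 2-oxopentanedioate (dimethyl 2-oxoglutarate)
Product: 18 dimethyl 2,2-dimethoxypentanedioate
Conditions: HC(OMe)3, MeOH, H2SO4 (cat.), reflux
Reagents that add atoms: trimethyl orthoformate COC(OC)OC; methanol CO
Why: Acid-catalysed ketalisation of the electrophilic α-keto ester, with the orthoformate as water scavenger.

Step 10
Reactants: 18 dimethyl 2,2-dimethoxypentanedioate
Product: 19 dimethyl (Z)-2-methoxypent-2-enedioate
Conditions: TsOH (cat.), neat, 150 °C, MeOH distilled off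
Reagents that add atoms: none
Why: Acid-catalysed thermal elimination of methanol from the ketal (enol ether formation) can only place the double bond between C2 and C3, and is driven by removal of methanol.

Step 11
Reactants: 19 dimethyl (Z)-2-methoxypent-2-enedioate
Product: 22 methyl 3-methoxy-2-oxo-2H-pyran-5-carboxylate, via enaminone 20 (not isolated), via hydroxymethylene diester 21 (not isolated)
Conditions: Me2NCH(OMe)2, PhMe, 90 °C; then AcOH–H2O, H2SO4 (cat.), 80 °C
Reagents that add atoms: N,N-dimethylformamide dimethyl acetal COC(OC)N(C)C; water O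
Why: The doubly activated C4 methylene condenses with the amide acetal, acid hydrolysis unmasks the hydroxymethylene group, and after equilibration of the push–pull diene its enol oxygen lactonises onto the C1 ester, the formylglutaconate-to-coumalate ring closure.

Step 12
Reactants: 16 the cyclic silyl ketene acetal; 22 methyl 3-methoxy-2-oxo-2H-pyran-5-carboxylate (1.5–2 equiv)
Product: 25 methyl (2R,3S)-3-[(tert-butyldimethylsilyloxy)methyl]-7-methoxy-2-[3-methoxy-4-(triisopropylsilyloxy)phenyl]-2,3-dihydro-1-benzofuran-5-carboxylate, via bicyclic lactone 23 (not isolated), via cyclohexadiene 24 (not isolated)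
Conditions: PhMe, 110 °C, sealed tube, argon
Reagents that add atoms: none
Why: The electron-rich C=C of 16 adds across C3 and C6 of the electron-poor pyrone in an inverse-electron-demand (4+2) cycloaddition that forms C3a–C4 and C7a–C7, the bridged lactone 23 extrudes CO2 by retro-(4+2), and diene 24 aromatises by 1,2-elimination of tert-butyldimethylsilanol. The closest known reaction type is the benzannulation of coumalate esters with ketene acetals to give 4-alkoxybenzoates. Ring A, a six-membered carbocycle, is closed by the intermolecular (4+2) cycloaddition itself, both of its new bonds being made in that event. No stereocentre is created, the transient centres vanish on aromatisation, and C2 and C3 are spectators because only the former lactone α-carbon takes part. The step needs regioselectivity, secured because the nucleophilic β-carbon of the ketene acetal bonds to pyrone C6, the terminus activated by the C5 ester and the ring carbonyl; it also needs loss of the exocyclic silanolate in preference to cleavage of the ring C–O bond, which the better leaving group and the intact five-membered ring favour.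

Step 13
Reactants: 25 the dihydrobenzofuran methyl ester
Product: 26 {(2R,3S)-3-[(tert-butyldimethylsilyloxy)methyl]-7-methoxy-2-[3-methoxy-4-(triisopropylsilyloxy)phenyl]-2,3-dihydro-1-benzofuran-5-yl}methanol
Conditions: iBu2AlH, CH2Cl2, −78 to 0 °C; Rochelle salt work-up
Reagents that add atoms: none
Why: Aluminium hydride reduction of the aryl ester to the benzylic alcohol leaves silyl ethers untouched.

Step 14
Reactants: 26 the benzylic alcohol
Product: 27 (2R,3S)-3-[(tert-butyldimethylsilyloxy)methyl]-7-methoxy-2-[3-methoxy-4-(triisopropylsilyloxy)phenyl]-2,3-dihydro-1-benzofuran-5-carbaldehyde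
Conditions: MnO2, CH2Cl2, rt
Reagents that add atoms: none
Why: MnO2 oxidises the electron-rich benzylic alcohol selectively to the aldehyde without over-oxidation.

Step 15
Reactants: 28 3,5-dihydroxybenzaldehyde
Product: 29 3,5-bis(triisopropylsilyloxy)benzaldehyde
Conditions: TIPSCl, imidazole, DMF, rt
Reagents that add atoms: triisopropylsilyl chloride CC(C)[Si](Cl)(C(C)C)C(C)C
Why: Imidazole-promoted silylation of both phenols gives ethers that should survive the basic olefination.

Step 16
Reactants: 29 3,5-bis(triisopropylsilyloxy)benzaldehyde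
Product: 30 [3,5-bis(triisopropylsilyloxy)phenyl]methanol
Conditions: NaBH4, EtOH–THF, 0 °C
Reagents that add atoms: none
Why: Borohydride reduction of the aldehyde is compatible with hindered aryl silyl ethers at 0 °C.

Step 17
Reactants: 30 [3,5-bis(triisopropylsilyloxy)phenyl]methanol
Product: 31 1-(bromomethyl)-3,5-bis(triisopropylsilyloxy)benzene
Conditions: CBr4, PPh3, CH2Cl2, 0 °C
Reagents that add atoms: carbon tetrabromide BrC(Br)(Br)Br
Why: Appel bromination converts the benzylic alcohol into the bromide under neutral conditions.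

Step 18
Reactants: 31 the benzylic bromide
Product: 32 diethyl {[3,5-bis(triisopropylsilyloxy)phenyl]methyl}phosphonate
Conditions: P(OEt)3, neat, 130 °C
Reagents that add atoms: triethyl phosphite CCOP(OCC)OCC
Why: Michaelis–Arbuzov reaction of a reactive benzylic bromide with triethyl phosphite.

Step 19
Reactants: 32 the benzylphosphonate; 27 the C5 aldehyde
Product: 34 (2R,3S)-5-{(E)-2-[3,5-bis(triisopropylsilyloxy)phenyl]ethenyl}-3-[(tert-butyldimethylsilyloxy)methyl]-7-methoxy-2-[3-methoxy-4-(triisopropylsilyloxy)phenyl]-2,3-dihydro-1-benzofuran, via phosphonate carbanion sodium salt 33 (not isolated)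
Conditions: NaH, 15-crown-5 (cat.), THF, 0 °C; then 27, 0 °C to rt
Reagents that add atoms: none
Why: Horner–Wadsworth–Emmons olefination of a non-enolisable aryl aldehyde with a benzylphosphonate anion should give the (E)-stilbene, and no acidic stereocentre is present.

Step 20
Reactants: 34 the tetrasilyl ether
Product: 35 gnetofuran A, 5-{(E)-2-[(2R,3S)-2-(4-hydroxy-3-methoxyphenyl)-3-(hydroxymethyl)-7-methoxy-2,3-dihydro-1-benzofuran-5-yl]ethenyl}benzene-1,3-diol
Conditions: Bu4NF (excess), AcOH, THF, 0 °C to rt, dark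
Reagents that add atoms: none
Why: Fluoride cleaves the three aryl TIPS ethers and the primary TBS ether, the acetic acid buffer keeping phenoxide concentration low so that the para-hydroxybenzylic ether at C2 should not open to a quinone methide.

**Compound list**

1 | vanillin | COc1cc(C=O)ccc1O | starting material
2 | 3-methoxy-4-(triisopropylsilyloxy)benzaldehyde | COc1cc(C=O)ccc1O[Si](C(C)C)(C(C)C)C(C)C | intermediate
3 | (R)-4-benzyloxazolidin-2-one | O=C1N[C@H](Cc2ccccc2)CO1 | starting material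
4 | pent-4-enoyl chloride | C=CCCC(=O)Cl | starting material
5 | (R)-4-benzyl-3-(pent-4-enoyl)oxazolidin-2-one | C=CCCC(=O)N1C(=O)OC[C@H]1Cc1ccccc1 | intermediate
6 | (Z)-dibutylboron enolate of 5 | C=CC/C=C(\OB(CCCC)CCCC)N1C(=O)OC[C@H]1Cc1ccccc1 | intermediate
7 | dibutylboron aldolate of 8 | C=CC[C@@H](C(=O)N1C(=O)OC[C@H]1Cc1ccccc1)[C@@H](OB(CCCC)CCCC)c1ccc(O[Si](C(C)C)(C(C)C)C(C)C)c(OC)c1 | intermediate
8 | (R)-4-benzyl-3-{(2R)-2-[(R)-hydroxy(3-methoxy-4-(triisopropylsilyloxy)phenyl)methyl]pent-4-enoyl}oxazolidin-2-one | C=CC[C@@H](C(=O)N1C(=O)OC[C@H]1Cc1ccccc1)[C@@H](O)c1ccc(O[Si](C(C)C)(C(C)C)C(C)C)c(OC)c1 | intermediate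
9 | (1R,2S)-1-[3-methoxy-4-(triisopropylsilyloxy)phenyl]-2-(prop-2-en-1-yl)propane-1,3-diol | C=CC[C@@H](CO)[C@@H](O)c1ccc(O[Si](C(C)C)(C(C)C)C(C)C)c(OC)c1 | intermediate
10 | (1R,2S)-2-[(tert-butyldimethylsilyloxy)methyl]-1-[3-methoxy-4-(triisopropylsilyloxy)phenyl]pent-4-en-1-ol | C=CC[C@@H](CO[Si](C)(C)C(C)(C)C)[C@@H](O)c1ccc(O[Si](C(C)C)(C(C)C)C(C)C)c(OC)c1 | intermediate
11 | (4S,5R)-4-[(tert-butyldimethylsilyloxy)methyl]-5-[3-methoxy-4-(triisopropylsilyloxy)phenyl]pentane-1,2,5-triol (both C2 epimers) | OCC(O)C[C@@H](CO[Si](C)(C)C(C)(C)C)[C@@H](O)c1ccc(O[Si](C(C)C)(C(C)C)C(C)C)c(OC)c1 | intermediate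
12 | (3S,4R)-3-[(tert-butyldimethylsilyloxy)methyl]-4-hydroxy-4-[3-methoxy-4-(triisopropylsilyloxy)phenyl]butanal | O=CC[C@@H](CO[Si](C)(C)C(C)(C)C)[C@@H](O)c1ccc(O[Si](C(C)C)(C(C)C)C(C)C)c(OC)c1 | intermediate
13 | (4S,5R)-4-[(tert-butyldimethylsilyloxy)methyl]-5-[3-methoxy-4-(triisopropylsilyloxy)phenyl]oxolan-2-ol (anomer mixture) | COc1cc([C@@H]2OC(O)C[C@H]2CO[Si](C)(C)C(C)(C)C)ccc1O[Si](C(C)C)(C(C)C)C(C)C | intermediate
14 | (4S,5R)-4-[(tert-butyldimethylsilyloxy)methyl]-5-[3-methoxy-4-(triisopropylsilyloxy)phenyl]oxolan-2-one | COc1cc([C@@H]2OC(=O)C[C@H]2CO[Si](C)(C)C(C)(C)C)ccc1O[Si](C(C)C)(C(C)C)C(C)C | intermediate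
15 | lithium enolate of 14 | COc1cc([C@@H]2OC(O[Li])=C[C@H]2CO[Si](C)(C)C(C)(C)C)ccc1O[Si](C(C)C)(C(C)C)C(C)C | intermediate
16 | (2R,3S)-5-(tert-butyldimethylsilyloxy)-3-[(tert-butyldimethylsilyloxy)methyl]-2-[3-methoxy-4-(triisopropylsilyloxy)phenyl]-2,3-dihydrofuran | COc1cc([C@@H]2OC(O[Si](C)(C)C(C)(C)C)=C[C@H]2CO[Si](C)(C)C(C)(C)C)ccc1O[Si](C(C)C)(C(C)C)C(C)C | intermediate
17 | dimethyl 2-oxopentanedioate | COC(=O)CCC(=O)C(=O)OC | starting material
18 | dimethyl 2,2-dimethoxypentanedioate | COC(=O)CCC(OC)(OC)C(=O)OC | intermediate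
19 | dimethyl (Z)-2-methoxypent-2-enedioate | COC(=O)/C(OC)=C/CC(=O)OC | intermediate
20 | dimethyl 4-[(dimethylamino)methylidene]-2-methoxypent-2-enedioate (geometry not fixed) | COC(=O)C(OC)=CC(=CN(C)C)C(=O)OC | intermediate
21 | dimethyl 4-(hydroxymethylidene)-2-methoxypent-2-enedioate (geometry not fixed) | COC(=O)C(OC)=CC(=CO)C(=O)OC | intermediate
22 | methyl 3-methoxy-2-oxo-2H-pyran-5-carboxylate | COC(=O)C1=COC(=O)C(OC)=C1 | intermediate
23 | bridged 2-oxabicyclo[2.2.2]oct-5-en-3-one lactone from addition of the C=C of 16 across C3 and C6 of 22 (transient centres undefined) | COc1cc([C@@H]2OC3(O[Si](C)(C)C(C)(C)C)C([C@H]2CO[Si](C)(C)C(C)(C)C)C4OC(=O)C3(OC)C=C4C(=O)OC)ccc1O[Si](C(C)C)(C(C)C)C(C)C | intermediate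
24 | methyl (2R,3S)-7a-(tert-butyldimethylsilyloxy)-3-[(tert-butyldimethylsilyloxy)methyl]-7-methoxy-2-[3-methoxy-4-(triisopropylsilyloxy)phenyl]-2,3,3a,7a-tetrahydro-1-benzofuran-5-carboxylate (C3a, C7a undefined) | COc1cc([C@@H]2OC3(O[Si](C)(C)C(C)(C)C)C(OC)=CC(C(=O)OC)=CC3[C@H]2CO[Si](C)(C)C(C)(C)C)ccc1O[Si](C(C)C)(C(C)C)C(C)C | intermediate
25 | methyl (2R,3S)-3-[(tert-butyldimethylsilyloxy)methyl]-7-methoxy-2-[3-methoxy-4-(triisopropylsilyloxy)phenyl]-2,3-dihydro-1-benzofuran-5-carboxylate | COc1cc([C@@H]2Oc3c(OC)cc(C(=O)OC)cc3[C@H]2CO[Si](C)(C)C(C)(C)C)ccc1O[Si](C(C)C)(C(C)C)C(C)C | intermediate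
26 | {(2R,3S)-3-[(tert-butyldimethylsilyloxy)methyl]-7-methoxy-2-[3-methoxy-4-(triisopropylsilyloxy)phenyl]-2,3-dihydro-1-benzofuran-5-yl}methanol | COc1cc([C@@H]2Oc3c(OC)cc(CO)cc3[C@H]2CO[Si](C)(C)C(C)(C)C)ccc1O[Si](C(C)C)(C(C)C)C(C)C | intermediate
27 | (2R,3S)-3-[(tert-butyldimethylsilyloxy)methyl]-7-methoxy-2-[3-methoxy-4-(triisopropylsilyloxy)phenyl]-2,3-dihydro-1-benzofuran-5-carbaldehyde | COc1cc([C@@H]2Oc3c(OC)cc(C=O)cc3[C@H]2CO[Si](C)(C)C(C)(C)C)ccc1O[Si](C(C)C)(C(C)C)C(C)C | intermediate
28 | 3,5-dihydroxybenzaldehyde | O=Cc1cc(O)cc(O)c1 | starting material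
29 | 3,5-bis(triisopropylsilyloxy)benzaldehyde | O=Cc1cc(O[Si](C(C)C)(C(C)C)C(C)C)cc(O[Si](C(C)C)(C(C)C)C(C)C)c1 | intermediate
30 | [3,5-bis(triisopropylsilyloxy)phenyl]methanol | OCc1cc(O[Si](C(C)C)(C(C)C)C(C)C)cc(O[Si](C(C)C)(C(C)C)C(C)C)c1 | intermediate
31 | 1-(bromomethyl)-3,5-bis(triisopropylsilyloxy)benzene | BrCc1cc(O[Si](C(C)C)(C(C)C)C(C)C)cc(O[Si](C(C)C)(C(C)C)C(C)C)c1 | intermediate
32 | diethyl {[3,5-bis(triisopropylsilyloxy)phenyl]methyl}phosphonate | CCOP(=O)(OCC)Cc1cc(O[Si](C(C)C)(C(C)C)C(C)C)cc(O[Si](C(C)C)(C(C)C)C(C)C)c1 | intermediate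
33 | sodium salt of the benzylic carbanion of 32 | CCOP(=O)(OCC)[CH-]c1cc(O[Si](C(C)C)(C(C)C)C(C)C)cc(O[Si](C(C)C)(C(C)C)C(C)C)c1.[Na+] | intermediate
34 | (2R,3S)-5-{(E)-2-[3,5-bis(triisopropylsilyloxy)phenyl]ethenyl}-3-[(tert-butyldimethylsilyloxy)methyl]-7-methoxy-2-[3-methoxy-4-(triisopropylsilyloxy)phenyl]-2,3-dihydro-1-benzofuran | COc1cc([C@@H]2Oc3c(OC)cc(/C=C/c4cc(O[Si](C(C)C)(C(C)C)C(C)C)cc(O[Si](C(C)C)(C(C)C)C(C)C)c4)cc3[C@H]2CO[Si](C)(C)C(C)(C)C)ccc1O[Si](C(C)C)(C(C)C)C(C)C | intermediate
35 | gnetofuran A | COc1cc([C@@H]2Oc3c(OC)cc(/C=C/c4cc(O)cc(O)c4)cc3[C@H]2CO)ccc1O | target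

**Step count and risks**

Total steps: 20. Longest linear sequence: 12 steps (1 or 2, then 3, 4, 5, 6, 7, 8, 12, 13, 14, 19, 20).

Steps most likely to fail:

1. Step 12. The cycloaddition may be slow, because the methoxy donor sits on a diene terminus and one new bond joins two fully substituted carbons. Silyl transfer to the pyrone-derived enolate may divert the reaction into conjugate addition and pyrone ring opening. During aromatisation the ring C–O bond may cleave instead of silanol being lost. Fallback: ring A is taken from a preformed arene; the fallback sets out from aldehyde 2 and auxiliary 3 and comes back to the route at 25. Commercial methyl vanillate F1 is O-allylated (allyl bromide, K2CO3) to methyl 4-(allyloxy)-3-methoxybenzoate F2, and Claisen rearrangement at about 200 °C gives methyl 3-allyl-4-hydroxy-5-methoxybenzoate F3, whose phenol is protected as the methoxymethyl ether F4. Lemieux–Johnson cleavage gives the arylacetaldehyde F5 and Pinnick oxidation the arylacetic acid F6, which is joined to 3 (pivaloyl chloride, Et3N, LiCl) as the imide F7. Evans syn-aldol reaction of F7 with 2 gives the aldol F8, and NaBH4 in THF–water removes the auxiliary to give the diol F9. Acid (TsOH, wet CH2Cl2) then removes the methoxymethyl group and closes O1–C2 through the para-silyloxybenzyl cation to the thermodynamically preferred trans-dihydrobenzofuran alcohol F10, and silylation with TBSCl gives 25.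

2. Step 11. The methoxy enol ether may hydrolyse during the acidic unmasking, the push–pull diene may oligomerise, or the geometry needed for lactonisation may not be reached. Fallback: the C7 oxygen is introduced after the benzannulation; the fallback sets out from ketene acetal 16 and comes back at 25. Commercial methyl coumalate F11 is brominated at C3 (pyridinium tribromide, AcOH) to methyl 3-bromo-2-oxo-2H-pyran-5-carboxylate F12, a more electron-poor diene. Heated with 16 as in step 12, it should give the 7-bromo ester F13. Palladium-catalysed C–O coupling with methanol (Pd2(dba)3, tBuBrettPhos, Cs2CO3, toluene) then converts F13 into 25, any aryl silyl ether lost under the basic coupling being restored with TIPSCl.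

3. Step 8. The lactone enolate may be silylated on carbon instead of oxygen, and the ketene acetal may hydrolyse during isolation. Fallback: an O-methyl ketene acetal is reached without strong base; the fallback sets out from lactone 14 and comes back at 25. O-Methylation of 14 with Me3OBF4 gives the lactonium tetrafluoroborate F14 (not isolated), NaOMe converts it into the cyclic orthoester F15, and Me3SiOTf with iPr2NEt eliminates the elements of methanol to give the O-methyl ketene acetal F16. Cycloaddition of F16 with pyrone 22, loss of CO2 and loss of methanol then give 25.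

**Further compounds**

F1 | step 12 | methyl 4-hydroxy-3-methoxybenzoate (methyl vanillate) | COC(=O)c1ccc(O)c(OC)c1
F2 | step 12 | methyl 4-(allyloxy)-3-methoxybenzoate | COC(=O)c1ccc(OCC=C)c(OC)c1
F3 | step 12 | methyl 3-allyl-4-hydroxy-5-methoxybenzoate | COC(=O)c1cc(CC=C)c(O)c(OC)c1
F4 | step 12 | methyl 3-allyl-5-methoxy-4-(methoxymethoxy)benzoate | COC(=O)c1cc(CC=C)c(OCOC)c(OC)c1
F5 | step 12 | methyl 3-methoxy-4-(methoxymethoxy)-5-(2-oxoethyl)benzoate | COC(=O)c1cc(CC=O)c(OCOC)c(OC)c1
F6 | step 12 | 2-[3-methoxy-5-(methoxycarbonyl)-2-(methoxymethoxy)phenyl]acetic acid | COC(=O)c1cc(CC(=O)O)c(OCOC)c(OC)c1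
F7 | step 12 | (R)-4-benzyl-3-{2-[3-methoxy-5-(methoxycarbonyl)-2-(methoxymethoxy)phenyl]acetyl}oxazolidin-2-one | COC(=O)c1cc(CC(=O)N2C(=O)OC[C@H]2Cc2ccccc2)c(OCOC)c(OC)c1
F8 | step 12 | (R)-4-benzyl-3-{(2R,3R)-3-hydroxy-2-[3-methoxy-5-(methoxycarbonyl)-2-(methoxymethoxy)phenyl]-3-[3-methoxy-4-(triisopropylsilyloxy)phenyl]propanoyl}oxazolidin-2-one | COC(=O)c1cc([C@@H](C(=O)N2C(=O)OC[C@H]2Cc2ccccc2)[C@@H](O)c2ccc(O[Si](C(C)C)(C(C)C)C(C)C)c(OC)c2)c(OCOC)c(OC)c1
F9 | step 12 | methyl 3-{(1R,2S)-1,3-dihydroxy-1-[3-methoxy-4-(triisopropylsilyloxy)phenyl]propan-2-yl}-5-methoxy-4-(methoxymethoxy)benzoate | COC(=O)c1cc([C@@H](CO)[C@@H](O)c2ccc(O[Si](C(C)C)(C(C)C)C(C)C)c(OC)c2)c(OCOC)c(OC)c1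
F10 | step 12 | methyl (2R,3S)-3-(hydroxymethyl)-7-methoxy-2-[3-methoxy-4-(triisopropylsilyloxy)phenyl]-2,3-dihydro-1-benzofuran-5-carboxylate | COc1cc([C@@H]2Oc3c(OC)cc(C(=O)OC)cc3[C@H]2CO)ccc1O[Si](C(C)C)(C(C)C)C(C)C
F11 | step 11 | methyl 2-oxo-2H-pyran-5-carboxylate (methyl coumalate) | COC(=O)C1=COC(=O)C=C1
F12 | step 11 | methyl 3-bromo-2-oxo-2H-pyran-5-carboxylate | COC(=O)C1=COC(=O)C(Br)=C1
F13 | step 11 | methyl (2R,3S)-7-bromo-3-[(tert-butyldimethylsilyloxy)methyl]-2-[3-methoxy-4-(triisopropylsilyloxy)phenyl]-2,3-dihydro-1-benzofuran-5-carboxylate | COc1cc([C@@H]2Oc3c(Br)cc(C(=O)OC)cc3[C@H]2CO[Si](C)(C)C(C)(C)C)ccc1O[Si](C(C)C)(C(C)C)C(C)C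
F14 | step 8 | O-methyl lactonium tetrafluoroborate of 14 | COc1cc([C@@H]2[O+]=C(OC)C[C@H]2CO[Si](C)(C)C(C)(C)C)ccc1O[Si](C(C)C)(C(C)C)C(C)C.F[B-](F)(F)F
F15 | step 8 | (4S,5R)-4-[(tert-butyldimethylsilyloxy)methyl]-2,2-dimethoxy-5-[3-methoxy-4-(triisopropylsilyloxy)phenyl]oxolane | COc1cc([C@@H]2OC(OC)(OC)C[C@H]2CO[Si](C)(C)C(C)(C)C)ccc1O[Si](C(C)C)(C(C)C)C(C)C
F16 | step 8 | (2R,3S)-3-[(tert-butyldimethylsilyloxy)methyl]-5-methoxy-2-[3-methoxy-4-(triisopropylsilyloxy)phenyl]-2,3-dihydrofuran | COc1cc([C@@H]2OC(OC)=C[C@H]2CO[Si](C)(C)C(C)(C)C)ccc1O[Si](C(C)C)(C(C)C)C(C)C
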